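## Retrosynthetic overview

1. Target 25 comes from dimethyl ether 24 (BCl3), 24 from tertiary alcohol 20 (alkoxide acylation with mixed anhydride 22), and 20 from silyl ether 19; the ester and the free peri phenols are installed only after the quinone ring exists.
2. The strategy rests on the quinone ring C1(=O)–C2(cyclobutyl)=C3(H)–C4(=O), fused at C4a/C8a to the 5,8-dioxygenated benzene ring. It is cut at C1–C2: C1, C4, C4a and C8a are the four-membered ring of a 2-hydroxybenzocyclobutenone, and C2/C3 are the two sp carbons of an alkyne on its carbinol carbon.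
3. Precursor 16 comes from lithium acetylide 15 and the mirror-symmetrical dione 7; 7 comes from 1 and 2 by aryne [2+2] cycloaddition, acetal hydrolysis, geminal dibromination and hydrolysis.
4. Alkyne 14 comes from ketone 8 and silylacetylene 9; its only stereocenter (the cyclobutane carbon that later carries the ester oxygen, R) is fixed by resolution as a camphanate ester.
5. Ring order: the benzene and cyclobutane rings are bought, the four-membered ketone ring is made first (step 1), and the quinone ring is made last (step 9).

Key step: step 9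

Remark on the chemistry: the stereocenter is (R) by CIP (O > quinonyl or alkynyl > CMe2 > CH2). Which separated camphanate carries it is to be assigned by X-ray diffraction, with the camphanate unit as internal reference. The naphthazarin is drawn in the tautomer of the target SMILES.

## Route

Step 1
Reactants: 1 2-bromo-1,4-dimethoxybenzene (1-bromo-2,5-dimethoxybenzene); 2 1,1-dimethoxyethene
Product: 4 3,6-dimethoxybenzocyclobutenone dimethyl acetal (1,1,3,6-tetramethoxy-1,2-dihydrobenzocyclobutene), via 3,6-dimethoxybenzyne 3 (not isolated)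
Conditions: NaNH2 (2 equiv), 2 (3 equiv), THF, reflux
Reagents that add atoms: none
Why: NaNH2 eliminates HBr to the symmetrical aryne 3, which should undergo stepwise polar [2+2] cycloaddition with the electron-rich ketene acetal (aryne–ketene acetal cycloaddition); the symmetry of 3 allows only one regioisomer.

Step 2
Reactants: 4 3,6-dimethoxybenzocyclobutenone dimethyl acetal
Product: 5 3,6-dimethoxybenzocyclobutenone
Conditions: 1 M aq. HCl, THF, rt
Reagents that add atoms: water, O
Why: Acid-catalysed acetal hydrolysis should free the strained ketone, which tolerates dilute acid and is kept away from the basic nucleophiles that open the four-membered ring.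

Step 3
Reactants: 5 3,6-dimethoxybenzocyclobutenone
Product: 6 2,2-dibromo-3,6-dimethoxybenzocyclobutenone
Conditions: NBS (2.2 equiv), AIBN (cat.), PhCF3, 85 °C
Reagents that add atoms: N-bromosuccinimide, O=C1CCC(=O)N1Br
Why: Wohl–Ziegler radical bromination should take place twice at the one CH2 group, which is both benzylic and alpha to the ketone; the non-polar radical conditions and the acyl-deactivated ring disfavour nuclear bromination.

Step 4
Reactants: 6 2,2-dibromo-3,6-dimethoxybenzocyclobutenone
Product: 7 3,6-dimethoxybenzocyclobutene-1,2-dione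
Conditions: 50% aq. H2SO4, 60 °C
Reagents that add atoms: water, O
Why: Acid hydrolysis of the geminal dibromide should give the second carbonyl; the dione and the aryl methyl ethers are stable to this medium.

Step 5
Reactants: 8 2,2-dimethylcyclobutanone; 9 ethynyltrimethylsilane
Product: 12 (R)-2,2-dimethyl-1-[(trimethylsilyl)ethynyl]cyclobutyl (1S,4R)-camphanate, via lithium (trimethylsilyl)acetylide 10 (not isolated), via racemic lithium alkoxide 11 (not isolated)
Conditions: 9, n-BuLi, THF, −78 °C; 8, −78 °C; (1S)-(−)-camphanic chloride, DMAP (cat.), −78 °C → rt; diastereomers separated on SiO2 and by crystallization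
Reagents that add atoms: (1S)-(−)-camphanic chloride, ClC(=O)[C@@]12CC[C@@](C)(C(=O)O1)C2(C)C
Why: 1,2-Addition of the acetylide to the strained ketone gives the racemic tertiary alkoxide, and in situ O-acylation with the enantiopure acid chloride turns it into two diastereomeric esters; the stereocenter is thus set by resolution, the (R)-carbinol ester being kept after X-ray assignment.

Step 6
Reactants: 12 (R)-2,2-dimethyl-1-[(trimethylsilyl)ethynyl]cyclobutyl (1S,4R)-camphanate
Product: 13 (R)-1-ethynyl-2,2-dimethylcyclobutan-1-ol
Conditions: KOH, MeOH–THF–H2O, 50 °C; aqueous phase later acidified (HCl) to recover the acid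
Reagents that add atoms: none
Why: Saponification at the acyl carbon leaves the carbinol C–O bond and its configuration untouched, and the same basic methanol should protodesilylate the alkynylsilane.

Step 7
Reactants: 13 (R)-1-ethynyl-2,2-dimethylcyclobutan-1-ol
Product: 14 (R)-triethyl[(1-ethynyl-2,2-dimethylcyclobutyl)oxy]silane
Conditions: Et3SiOTf, 2,6-lutidine, CH2Cl2, 0 °C → rt
Reagents that add atoms: triethylsilyl triflate, CC[Si](CC)(CC)OS(=O)(=O)C(F)(F)F
Why: The silyl triflate should silylate even this crowded tertiary alcohol, masking the hydroxyl for the acetylide addition and the thermolysis.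

Step 8
Reactants: 14 (R)-triethyl[(1-ethynyl-2,2-dimethylcyclobutyl)oxy]silane; 7 3,6-dimethoxybenzocyclobutene-1,2-dione
Product: 16 2-hydroxy-3,6-dimethoxy-2-{[(R)-2,2-dimethyl-1-(triethylsilyloxy)cyclobutyl]ethynyl}benzocyclobuten-1(2H)-one (both epimers at the new carbinol carbon), via lithium acetylide 15 (not isolated)
Conditions: n-BuLi (1.0 equiv), THF, −78 °C; cannulated into 7 (1.1 equiv), THF, −78 °C; sat. aq. NH4Cl, −78 °C
Reagents that add atoms: none
Why: Acetylide 1,2-addition to one of the two equivalent carbonyls of the strained dione should stop at mono-addition, since the alkoxide formed deactivates the remaining ketone at low temperature; the new carbinol carbon forms without control, which is harmless because it becomes the C4 carbonyl.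

Step 9
Reactants: 16 2-hydroxy-3,6-dimethoxy-2-{[(R)-2,2-dimethyl-1-(triethylsilyloxy)cyclobutyl]ethynyl}benzocyclobuten-1(2H)-one
Product: 19 2-[(R)-2,2-dimethyl-1-(triethylsilyloxy)cyclobutyl]-5,8-dimethoxy-1,4-naphthoquinone, via o-quinoid alkynyl ketene 17 (not isolated), via aryl/phenoxyl diradical 18 (not isolated)
Conditions: degassed p-xylene (0.02 M), 140 °C
Reagents that add atoms: none
Why: Heating opens the strained four-membered ring of 16 by conrotatory four-electron electrocyclic cleavage of the C(=O)–C(OH) bond with the hydroxyl turning outward, so that the o-quinoid ketene 17 has its alkynyl group pointed at the ketene carbon. That carbon then bonds to the far alkyne carbon, which closes the six-membered quinone ring (bond formation from the ketene carbon to the alkyne terminus in the plane of the alkyne, formally a 6-endo closure) and restores the benzene ring, giving diradical 18; transfer of the hydroxyl hydrogen to the aryl radical carbon, the future C3, then delivers the quinone at its final oxidation level. The closest known reaction type is the thermal rearrangement of 4-alkynyl-4-hydroxycyclobutenones and their benzo-fused analogues to 1,4-quinones (Moore rearrangement). No stereocenter is formed: the epimeric benzocyclobutenol carbon becomes the C4 carbonyl, and the (R)-carbinol carbon is a fully substituted spectator that cannot epimerize. The step needs six- over five-membered closure (quinone against alkylidene indanedione), which is secured by the alkyne terminus being a saturated quaternary carbon that gives no stabilization to the exocyclic vinyl radical of the five-membered path; regiochemistry needs no control because dione 7 is symmetrical.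

Step 10
Reactants: 19 2-[(R)-2,2-dimethyl-1-(triethylsilyloxy)cyclobutyl]-5,8-dimethoxy-1,4-naphthoquinone
Product: 20 2-[(R)-1-hydroxy-2,2-dimethylcyclobutyl]-5,8-dimethoxy-1,4-naphthoquinone
Conditions: HF·pyridine, THF–pyridine, 0 °C → rt
Reagents that add atoms: none
Why: Fluoride-driven Si–O cleavage under buffered, weakly acidic conditions should spare the quinone, and ionization or ring expansion at the carbinol carbon is disfavoured by the electron-poor quinone attached to it.

Step 11
Reactants: 21 angelic acid, (Z)-2-methylbut-2-enoic acid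
Product: 22 angelic 2,4,6-trichlorobenzoic anhydride
Conditions: 2,4,6-trichlorobenzoyl chloride, Et3N, toluene, 0 °C → rt; filtered, used as solution
Reagents that add atoms: 2,4,6-trichlorobenzoyl chloride, O=C(Cl)c1c(Cl)cc(Cl)cc1Cl
Why: Mixed-anhydride formation of the Yamaguchi type activates the acid under mild conditions that should not isomerize the Z double bond, unlike conversion to the acid chloride.

Step 12
Reactants: 20 2-[(R)-1-hydroxy-2,2-dimethylcyclobutyl]-5,8-dimethoxy-1,4-naphthoquinone; 22 angelic 2,4,6-trichlorobenzoic anhydride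
Product: 24 (R)-1-(5,8-dimethoxy-1,4-dioxo-1,4-dihydronaphthalen-2-yl)-2,2-dimethylcyclobutyl (Z)-2-methylbut-2-enoate, via lithium alkoxide 23 (not isolated)
Conditions: LiN(SiMe3)2 (1.05 equiv), THF, −78 °C; 22 (1.5 equiv), −78 → 0 °C; sat. aq. NH4Cl
Reagents that add atoms: none
Why: The lithium alkoxide of the hindered tertiary alcohol should attack the angeloyl carbonyl of the mixed anhydride, the aroyl carbonyl being shielded by two ortho chlorines (alkoxide acylation with a Yamaguchi anhydride); without a nucleophilic amine catalyst the Z geometry is kept, and the carbinol configuration is untouched because only the O–H bond reacts.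

Step 13
Reactants: 24 (R)-1-(5,8-dimethoxy-1,4-dioxo-1,4-dihydronaphthalen-2-yl)-2,2-dimethylcyclobutyl (Z)-2-methylbut-2-enoate
Product: 25 (R)-1-(5,8-dihydroxy-1,4-dioxo-1,4-dihydronaphthalen-2-yl)-2,2-dimethylcyclobutyl (Z)-2-methylbut-2-enoate (CNP0326301.1)
Conditions: BCl3 (4 equiv), CH2Cl2, −78 → −20 °C; then H2O
Reagents that add atoms: none
Why: Each methoxy group is peri to a quinone carbonyl, so BCl3 should chelate and cleave both O–CH3 bonds at low temperature (chelation-assisted demethylation), while ionization of the tertiary ester is disfavoured by the electron-poor quinone on the carbinol carbon.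

## Compound list

1 | 2-bromo-1,4-dimethoxybenzene (1-bromo-2,5-dimethoxybenzene) | COc1ccc(OC)c(Br)c1 | starting material
2 | 1,1-dimethoxyethene | C=C(OC)OC | starting material
3 | 3,6-dimethoxybenzyne | COC1=CC=C(OC)C#C1 | intermediate
4 | 3,6-dimethoxybenzocyclobutenone dimethyl acetal | COc1ccc(OC)c2c1CC2(OC)OC | intermediate
5 | 3,6-dimethoxybenzocyclobutenone | COc1ccc(OC)c2c1CC2=O | intermediate
6 | 2,2-dibromo-3,6-dimethoxybenzocyclobutenone | COc1ccc(OC)c2c1C(Br)(Br)C2=O | intermediate
7 | 3,6-dimethoxybenzocyclobutene-1,2-dione | COc1ccc(OC)c2c1C(=O)C2=O | intermediate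
8 | 2,2-dimethylcyclobutanone | CC1(C)CCC1=O | starting material
9 | ethynyltrimethylsilane | C#C[Si](C)(C)C | starting material
10 | lithium (trimethylsilyl)acetylide | [Li]C#C[Si](C)(C)C | intermediate
11 | racemic lithium 2,2-dimethyl-1-[(trimethylsilyl)ethynyl]cyclobutan-1-olate | [Li]OC1(C#C[Si](C)(C)C)CCC1(C)C | intermediate
12 | (R)-2,2-dimethyl-1-[(trimethylsilyl)ethynyl]cyclobutyl (1S,4R)-camphanate | O=C(O[C@]1(C#C[Si](C)(C)C)CCC1(C)C)[C@@]12CC[C@@](C)(C(=O)O1)C2(C)C | intermediate
13 | (R)-1-ethynyl-2,2-dimethylcyclobutan-1-ol | O[C@]1(C#C)CCC1(C)C | intermediate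
14 | (R)-triethyl[(1-ethynyl-2,2-dimethylcyclobutyl)oxy]silane | CC[Si](CC)(CC)O[C@]1(C#C)CCC1(C)C | intermediate
15 | lithium acetylide of 14 | CC[Si](CC)(CC)O[C@]1(C#C[Li])CCC1(C)C | intermediate
16 | 2-hydroxy-3,6-dimethoxy-2-{[(R)-2,2-dimethyl-1-(triethylsilyloxy)cyclobutyl]ethynyl}benzocyclobuten-1(2H)-one, both epimers at the ring carbinol carbon | CC[Si](CC)(CC)O[C@]1(C#CC2(O)C(=O)c3c(OC)ccc(OC)c32)CCC1(C)C | intermediate
17 | o-quinoid alkynyl ketene from ring opening of 16 (hydroxyl outward, alkynyl toward the ketene) | CC[Si](CC)(CC)O[C@]1(C#C/C(O)=C2/C(OC)=CC=C(OC)C2=C=O)CCC1(C)C | intermediate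
18 | 4-hydroxy-5,8-dimethoxy-2-[(R)-2,2-dimethyl-1-(triethylsilyloxy)cyclobutyl]naphthalen-1-oxyl-3-yl diradical | CC[Si](CC)(CC)O[C@]1(c2[c]c(O)c3c(OC)ccc(OC)c3c2[O])CCC1(C)C | intermediate
19 | 2-[(R)-2,2-dimethyl-1-(triethylsilyloxy)cyclobutyl]-5,8-dimethoxy-1,4-naphthoquinone | CC[Si](CC)(CC)O[C@]1(C2=CC(=O)c3c(OC)ccc(OC)c3C2=O)CCC1(C)C | intermediate
20 | 2-[(R)-1-hydroxy-2,2-dimethylcyclobutyl]-5,8-dimethoxy-1,4-naphthoquinone | O[C@]1(C2=CC(=O)c3c(OC)ccc(OC)c3C2=O)CCC1(C)C | intermediate
21 | angelic acid, (Z)-2-methylbut-2-enoic acid | C/C=C(/C)C(=O)O | starting material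
22 | angelic 2,4,6-trichlorobenzoic anhydride | C/C=C(/C)C(=O)OC(=O)c1c(Cl)cc(Cl)cc1Cl | intermediate
23 | lithium alkoxide of 20 | [Li]O[C@]1(C2=CC(=O)c3c(OC)ccc(OC)c3C2=O)CCC1(C)C | intermediate
24 | (R)-1-(5,8-dimethoxy-1,4-dioxo-1,4-dihydronaphthalen-2-yl)-2,2-dimethylcyclobutyl (Z)-2-methylbut-2-enoate | C/C=C(/C)C(=O)O[C@]1(C2=CC(=O)c3c(OC)ccc(OC)c3C2=O)CCC1(C)C | intermediate
25 | (R)-1-(5,8-dihydroxy-1,4-dioxo-1,4-dihydronaphthalen-2-yl)-2,2-dimethylcyclobutyl (Z)-2-methylbut-2-enoate, CNP0326301.1 | C/C=C(/C)C(=O)O[C@]1(C2=CC(=O)c3c(O)ccc(O)c3C2=O)CCC1(C)C | target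

## Step count and risks

Total step count: 13. Longest linear sequence: 9 steps (steps 1, 2, 3, 4, 8, 9, 10, 12, 13).

The three steps most likely to fail:

Step 9. The ketene may close onto the near alkyne carbon (five-membered path), because the crowded far carbon is slow to bond, or material may be lost thermally before the ring opens. The fallback sets out from alkyne 14 and dione 7 and comes back at quinone 19; it replaces the diradical closure by a 6π electrocyclization, which has no ring-size ambiguity. Hydrostannation of 14 (Bu3SnH, PdCl2(PPh3)2 cat., THF, rt) should give the (E)-alkenylstannane F1. Tin–lithium exchange with n-BuLi (THF, −78 °C) gives the alkenyllithium F2, which is added to 7 at −78 °C to give the 2-alkenyl-2-hydroxybenzocyclobutenone F3. Heating in toluene at 110 °C opens the four-membered ring to the dienyl ketene F4, which electrocyclizes and enolizes to the naphthalene-1,4-diol F5. Oxidation with Ag2O in Et2O returns 19.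

Step 12. The crowded tertiary alkoxide may fail to acylate, the amide base may attack the quinone, or the acyl group may isomerize from Z to E. The fallback sets out from alcohol 13 (with anhydride 22 and dione 7) and comes back at 24; it places the ester before any quinone exists and omits steps 7 and 10. Alcohol 13 is deprotonated at oxygen only (LiN(SiMe3)2, 1.05 equiv, THF, −78 °C) to the lithium alkoxide F6, which is acylated with 22 to give the alkynyl angelate F7. Deprotonation of the terminal alkyne with LiN(SiMe3)2 at −78 °C gives the lithium acetylide F8, which adds to 7 to give the ester-bearing adduct F9. Thermolysis as in step 9 passes through the ketene F10 and the diradical F11 and gives 24.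

Step 13. The Lewis acid may ionize or cleave the tertiary ester, may isomerize Z to E during ether cleavage, or may stall after the first demethylation. The fallback sets out from alcohol 20 and comes back at target 25; it removes the methyl ethers before the ester is present. BCl3 (CH2Cl2, −78 → 0 °C, then H2O) on 20 gives the naphthazarin alcohol F12. Excess LiN(SiMe3)2 (3.3 equiv) gives the trilithium salt F13, and excess 22 acylates all three oxygens to give the tris-angelate F14. Brief K2CO3 in MeOH at 0 °C should cleave only the two aryl esters, whose leaving groups are acidic chelated phenoxides, leaving the hindered tertiary ester and giving 25.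

Further compounds
F1 | step 9 | triethyl({1-[(E)-2-(tributylstannyl)ethenyl]-2,2-dimethylcyclobutyl}oxy)silane, (S) by CIP with the spatial arrangement of 14 | CC[Si](CC)(CC)O[C@]1(/C=C/[Sn](CCCC)(CCCC)CCCC)CCC1(C)C
F2 | step 9 | (E)-alkenyllithium from F1 | CC[Si](CC)(CC)O[C@]1(/C=C/[Li])CCC1(C)C
F3 | step 9 | 2-hydroxy-3,6-dimethoxy-2-{(E)-2-[2,2-dimethyl-1-(triethylsilyloxy)cyclobutyl]ethenyl}benzocyclobuten-1(2H)-one, both epimers at the ring carbinol carbon | CC[Si](CC)(CC)O[C@]1(/C=C/C2(O)C(=O)c3c(OC)ccc(OC)c32)CCC1(C)C
F4 | step 9 | o-quinoid dienyl ketene from ring opening of F3 | CC[Si](CC)(CC)O[C@]1(/C=C/C(O)=C2/C(OC)=CC=C(OC)C2=C=O)CCC1(C)C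
F5 | step 9 | 2-[(R)-2,2-dimethyl-1-(triethylsilyloxy)cyclobutyl]-5,8-dimethoxynaphthalene-1,4-diol | CC[Si](CC)(CC)O[C@]1(c2cc(O)c3c(OC)ccc(OC)c3c2O)CCC1(C)C
F6 | step 12 | lithium (R)-1-ethynyl-2,2-dimethylcyclobutan-1-olate | [Li]O[C@]1(C#C)CCC1(C)C
F7 | step 12 | (R)-1-ethynyl-2,2-dimethylcyclobutyl (Z)-2-methylbut-2-enoate | C/C=C(/C)C(=O)O[C@]1(C#C)CCC1(C)C
F8 | step 12 | lithium acetylide of F7 | C/C=C(/C)C(=O)O[C@]1(C#C[Li])CCC1(C)C
F9 | step 12 | (R)-1-[(2-hydroxy-3,6-dimethoxy-1-oxo-1,2-dihydrobenzocyclobuten-2-yl)ethynyl]-2,2-dimethylcyclobutyl (Z)-2-methylbut-2-enoate, both epimers at the ring carbinol carbon | C/C=C(/C)C(=O)O[C@]1(C#CC2(O)C(=O)c3c(OC)ccc(OC)c32)CCC1(C)C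
F10 | step 12 | o-quinoid alkynyl ketene from ring opening of F9 | C/C=C(/C)C(=O)O[C@]1(C#C/C(O)=C2/C(OC)=CC=C(OC)C2=C=O)CCC1(C)C
F11 | step 12 | aryl/phenoxyl diradical from closure of F10 | C/C=C(/C)C(=O)O[C@]1(c2[c]c(O)c3c(OC)ccc(OC)c3c2[O])CCC1(C)C
F12 | step 13 | 5,8-dihydroxy-2-[(R)-1-hydroxy-2,2-dimethylcyclobutyl]-1,4-naphthoquinone | O[C@]1(C2=CC(=O)c3c(O)ccc(O)c3C2=O)CCC1(C)C
F13 | step 13 | trilithium salt of F12 | [Li]O[C@]1(C2=CC(=O)c3c(O[Li])ccc(O[Li])c3C2=O)CCC1(C)C
F14 | step 13 | tris-angelate of F12 (tertiary ester and both aryl esters) | C/C=C(/C)C(=O)O[C@]1(C2=CC(=O)c3c(OC(=O)/C(C)=C\C)ccc(OC(=O)/C(C)=C\C)c3C2=O)CCC1(C)C
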